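Ring C is disconnected at two bonds at once, C4–C4a and O1–C8a. Both end on neighbouring carbons of ring A, and the four-atom chain C4–C3–C2–O1 that spans them is a 3-aryloxetane opened at one CH2 group; since the two oxetane CH2 groups are enantiotopic, the choice between them creates C3. A palladium/chiral norbornene annulation of 1-iodo-3-(methoxymethoxy)benzene with the ring B oxetane (2'-OMe, 3'-OMOM, 4'-OBn) should thus deliver ring C, both skeletal bonds and the (3R) centre in one operation. The precursor oxetane is built from 3-bromo-2-methoxyphenol with every regiochemical choice fixed by the substrate; debenzylation, O-prenylation, aromatic Claisen rearrangement and a single acidic MOM cleavage finish the target.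

Key step: step 8

Remark: 3-bromo-2-methoxyphenol is assumed to be purchasable, and because the sense of induction of the chiral norbornene cannot be predicted, the cocatalyst antipode that gives (3R) is to be chosen by experiment.

Step 1
Reactants: 1 3-bromo-2-methoxyphenol
Product: 3 4-bromo-2-hydroxy-3-methoxybenzaldehyde, via salicyl alcohol 2 (not isolated)
Conditions: MgCl2, Et3N, (CH2O)n, MeCN, reflux
Reagents that add atoms: paraformaldehyde (as formaldehyde), C=O
Why: Magnesium-mediated ortho-formylation of a phenol (Casnati–Skattebøl reaction): the magnesium phenoxide delivers formaldehyde to the only free ortho carbon and a second formaldehyde oxidises the salicyl alkoxide by Oppenauer-type hydride transfer, so the aldehyde can only arise ortho to OH and para to Br.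

Step 2
Reactants: 3 4-bromo-2-hydroxy-3-methoxybenzaldehyde
Product: 4 4-bromo-3-methoxy-2-(methoxymethoxy)benzaldehyde
Conditions: MOMCl, i-Pr2NEt, CH2Cl2, 0 °C to rt
Reagents that add atoms: chloromethyl methyl ether (MOMCl), COCCl
Why: Williamson-type O-alkylation with an α-chloro ether masks the future O3' as a MOM acetal that is stable to base, organolithium, hydrogenation and hot carbonate.

Step 3
Reactants: 4 4-bromo-3-methoxy-2-(methoxymethoxy)benzaldehyde
Product: 6 4-bromo-3-methoxy-2-(methoxymethoxy)phenol, via aryl formate 5 (not isolated)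
Conditions: mCPBA, CH2Cl2, 0 °C to rt; aq NaHCO3 wash; then cat. K2CO3, MeOH, rt
Reagents that add atoms: mCPBA, OOC(=O)c1cccc(Cl)c1
Why: Baeyer–Villiger (Dakin-type) oxidation of an ortho-alkoxybenzaldehyde proceeds with aryl migration to the formate, the peracid is washed out, and methanolysis then frees the phenol that becomes O4'.

Step 4
Reactants: 6 4-bromo-3-methoxy-2-(methoxymethoxy)phenol
Product: 7 1-(benzyloxy)-4-bromo-3-methoxy-2-(methoxymethoxy)benzene
Conditions: BnBr, K2CO3, DMF, rt
Reagents that add atoms: benzyl bromide, BrCc1ccccc1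
Why: Williamson ether synthesis on the only free phenol puts on O4' a group that can later be removed by hydrogenolysis without touching the MOM acetals.

Step 5
Reactants: 7 1-(benzyloxy)-4-bromo-3-methoxy-2-(methoxymethoxy)benzene
Product: 10 [4-(benzyloxy)-2-methoxy-3-(methoxymethoxy)phenyl]boronic acid, via aryllithium 8 (not isolated), via lithium triisopropoxyborate 9 (not isolated)
Conditions: n-BuLi, THF, −78 °C; B(Oi-Pr)3, −78 °C to rt; aq NH4Cl
Reagents that add atoms: triisopropyl borate, CC(C)OB(OC(C)C)OC(C)C; water, O
Why: Bromine–lithium exchange at −78 °C outruns benzylic or ring deprotonation, and borate trapping followed by mild hydrolysis gives the boronic acid with the MOM acetal intact.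

Step 6
Reactants: 10 [4-(benzyloxy)-2-methoxy-3-(methoxymethoxy)phenyl]boronic acid; 11 3-iodooxetane
Product: 12 3-[4-(benzyloxy)-2-methoxy-3-(methoxymethoxy)phenyl]oxetane
Conditions: NiI2 (cat.), trans-2-aminocyclohexanol·HCl (cat.), NaHMDS, i-PrOH, 80 °C
Reagents that add atoms: none
Why: Nickel-catalysed alkyl–aryl Suzuki–Miyaura coupling of arylboronic acids with secondary alkyl iodides (amino alcohol ligand, alkoxide activation) is an established entry to 3-aryloxetanes, and all ether groups are inert to it.

Step 7
Reactants: 13 3-iodophenol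
Product: 14 1-iodo-3-(methoxymethoxy)benzene
Conditions: MOMCl, i-Pr2NEt, CH2Cl2, 0 °C to rt
Reagents that add atoms: chloromethyl methyl ether (MOMCl), COCCl
Why: Williamson-type MOM protection gives the future O7 a carbonate-stable group that flanks the future C8 and is removed in the same final operation as the MOM on O3'.

Step 8
Reactants: 14 1-iodo-3-(methoxymethoxy)benzene; 12 3-[4-(benzyloxy)-2-methoxy-3-(methoxymethoxy)phenyl]oxetane
Product: 15 (3R)-3-[4-(benzyloxy)-2-methoxy-3-(methoxymethoxy)phenyl]-7-(methoxymethoxy)chromane
Conditions: Pd(OAc)2 (10 mol%), RuPhos (2-dicyclohexylphosphino-2',6'-diisopropoxybiphenyl, 20 mol%), enantiopure methyl bicyclo[2.2.1]hept-2-ene-2-carboxylate (50 mol%, the enantiomer that delivers the (3R) configuration), Cs2CO3, 1,4-dioxane, 100 °C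
Reagents that add atoms: none
Why: Proposed new method: oxidative addition of 14 to zerovalent palladium, exo insertion of the chiral norbornene and C–H palladation at C4a give an aryl–norbornyl palladacycle of divalent palladium, which opens the strained oxetane of 12 at one CH2 in an SN2 sense (Cs+ assisting at oxygen) to an alkyl complex of tetravalent palladium; C4–C4a reductive elimination, norbornene extrusion by β-carbon elimination and C8a–O1 reductive elimination then release 15 and zerovalent palladium. The closest known reactions are palladium/norbornene annulations of aryl iodides with epoxides and aziridines (to 2,3-dihydrobenzofurans and indolines) and enantioselective Catellani reactions with enantiopure C2-substituted norbornenes; an oxetane has not served as the bifunctional partner. Ring C closes by intramolecular aryl–alkoxide C–O reductive elimination from a seven-membered oxapalladacycle, the six-membered-ring analogue of palladium-catalysed chroman-forming etherification, and the bulky dialkylbiarylphosphine is chosen so that this step outruns β-hydride loss from the alkoxide. C3 is not a reacting centre: it becomes stereogenic when the palladacycle, made chiral by the enantiopure norbornene bound in it, attacks one of the two enantiotopic oxetane CH2 groups. The step needs alkylation at C4a and not at C8, which the 7-OMOM group secures because it flanks C8–H and blocks palladation there, and this also prevents a second ortho alkylation; the C2 ester on the norbornene is expected to favour extrusion after a single alkylation, and the MOM, benzyl and methyl ethers are inert to Cs2CO3 at 100 °C.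

Step 9
Reactants: 15 (3R)-3-[4-(benzyloxy)-2-methoxy-3-(methoxymethoxy)phenyl]-7-(methoxymethoxy)chromane
Product: 16 4-[(3R)-7-(methoxymethoxy)chroman-3-yl]-3-methoxy-2-(methoxymethoxy)phenol
Conditions: H2 (1 atm), Pd/C, EtOAc–EtOH, rt
Reagents that add atoms: none
Why: Catalytic hydrogenolysis cleaves only the benzylic C–O bond of the benzyl ether, while the MOM acetals, the chroman ether bonds and the non-enolisable C3 centre are untouched.

Step 10
Reactants: 16 4-[(3R)-7-(methoxymethoxy)chroman-3-yl]-3-methoxy-2-(methoxymethoxy)phenol; 17 prenyl bromide (1-bromo-3-methylbut-2-ene)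
Product: 18 (3R)-3-[2-methoxy-3-(methoxymethoxy)-4-(3-methylbut-2-enyloxy)phenyl]-7-(methoxymethoxy)chromane
Conditions: K2CO3, acetone, 50 °C
Reagents that add atoms: none
Why: Williamson etherification of the only free phenol (O4') with an allylic bromide under weak-base conditions favours O- over C-alkylation.

Step 11
Reactants: 18 (3R)-3-[2-methoxy-3-(methoxymethoxy)-4-(3-methylbut-2-enyloxy)phenyl]-7-(methoxymethoxy)chromane
Product: 20 4-[(3R)-7-(methoxymethoxy)chroman-3-yl]-3-methoxy-2-(methoxymethoxy)-6-(2-methylbut-3-en-2-yl)phenol, via cyclohexadienone 19 (not isolated)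
Conditions: PhNEt2, 185 °C, sealed tube, argon
Reagents that add atoms: none
Why: Aromatic Claisen rearrangement: the [3,3] shift brings the dimethyl-substituted allyl terminus to C5', the only unsubstituted ortho carbon of O4' (C3' is blocked and rearrangement there is reversible), and tautomerisation of the dienone restores the phenol carrying the 1,1-dimethylallyl group, with the remote C3 centre unaffected.

Step 12
Reactants: 20 4-[(3R)-7-(methoxymethoxy)chroman-3-yl]-3-methoxy-2-(methoxymethoxy)-6-(2-methylbut-3-en-2-yl)phenol
Product: 21 4-[(3R)-7-hydroxychroman-3-yl]-3-methoxy-6-(2-methylbut-3-en-2-yl)benzene-1,2-diol (CNP0167796.1)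
Conditions: 2 M aq HCl, MeOH–THF (degassed), 40 °C
Reagents that add atoms: none
Why: Acid-catalysed acetal cleavage (transacetalisation to dimethoxymethane) removes both aryl MOM ethers under conditions in which the monosubstituted vinyl group on a quaternary carbon is protonated only slowly and C3 has no pathway for epimerisation.

Compound list
1 | 3-bromo-2-methoxyphenol | COc1c(O)cccc1Br | starting material
2 | 3-bromo-6-(hydroxymethyl)-2-methoxyphenol (formed in the flask as its magnesium salt) | COc1c(O)c(CO)ccc1Br | intermediate
3 | 4-bromo-2-hydroxy-3-methoxybenzaldehyde | COc1c(O)c(C=O)ccc1Br | intermediate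
4 | 4-bromo-3-methoxy-2-(methoxymethoxy)benzaldehyde | COCOc1c(C=O)ccc(Br)c1OC | intermediate
5 | 4-bromo-3-methoxy-2-(methoxymethoxy)phenyl formate (formed in the flask) | COCOc1c(OC=O)ccc(Br)c1OC | intermediate
6 | 4-bromo-3-methoxy-2-(methoxymethoxy)phenol | COCOc1c(O)ccc(Br)c1OC | intermediate
7 | 1-(benzyloxy)-4-bromo-3-methoxy-2-(methoxymethoxy)benzene | COCOc1c(OCc2ccccc2)ccc(Br)c1OC | intermediate
8 | [4-(benzyloxy)-2-methoxy-3-(methoxymethoxy)phenyl]lithium (formed in the flask) | [Li]c1ccc(OCc2ccccc2)c(OCOC)c1OC | intermediate
9 | lithium [4-(benzyloxy)-2-methoxy-3-(methoxymethoxy)phenyl]triisopropoxyborate (formed in the flask) | [Li+].CC(C)O[B-](OC(C)C)(OC(C)C)c1ccc(OCc2ccccc2)c(OCOC)c1OC | intermediate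
10 | [4-(benzyloxy)-2-methoxy-3-(methoxymethoxy)phenyl]boronic acid | OB(O)c1ccc(OCc2ccccc2)c(OCOC)c1OC | intermediate
11 | 3-iodooxetane | IC1COC1 | starting material
12 | 3-[4-(benzyloxy)-2-methoxy-3-(methoxymethoxy)phenyl]oxetane | COCOc1c(OCc2ccccc2)ccc(C2COC2)c1OC | intermediate
13 | 3-iodophenol | Oc1cccc(I)c1 | starting material
14 | 1-iodo-3-(methoxymethoxy)benzene | COCOc1cccc(I)c1 | intermediate
15 | (3R)-3-[4-(benzyloxy)-2-methoxy-3-(methoxymethoxy)phenyl]-7-(methoxymethoxy)chromane, the (3R)-isoflavan with 7-OMOM, 2'-OMe, 3'-OMOM and 4'-OBn | COc1c([C@@H]2COc3cc(OCOC)ccc3C2)ccc(OCc2ccccc2)c1OCOC | intermediate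
16 | 4-[(3R)-7-(methoxymethoxy)chroman-3-yl]-3-methoxy-2-(methoxymethoxy)phenol | COc1c([C@@H]2COc3cc(OCOC)ccc3C2)ccc(O)c1OCOC | intermediate
17 | prenyl bromide (1-bromo-3-methylbut-2-ene) | CC(C)=CCBr | starting material
18 | (3R)-3-[2-methoxy-3-(methoxymethoxy)-4-(3-methylbut-2-enyloxy)phenyl]-7-(methoxymethoxy)chromane | COc1c([C@@H]2COc3cc(OCOC)ccc3C2)ccc(OCC=C(C)C)c1OCOC | intermediate
19 | 3-methoxy-2-(methoxymethoxy)-4-[(3R)-7-(methoxymethoxy)chroman-3-yl]-6-(2-methylbut-3-en-2-yl)cyclohexa-2,4-dienone (formed in the flask, C5' configuration not defined) | C=CC(C)(C)C1C=C([C@@H]2COc3cc(OCOC)ccc3C2)C(OC)=C(OCOC)C1=O | intermediate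
20 | 4-[(3R)-7-(methoxymethoxy)chroman-3-yl]-3-methoxy-2-(methoxymethoxy)-6-(2-methylbut-3-en-2-yl)phenol | C=CC(C)(C)c1cc([C@@H]2COc3cc(OCOC)ccc3C2)c(OC)c(OCOC)c1O | intermediate
21 | 4-[(3R)-7-hydroxychroman-3-yl]-3-methoxy-6-(2-methylbut-3-en-2-yl)benzene-1,2-diol | C=CC(C)(C)c1cc([C@@H]2COc3cc(O)ccc3C2)c(OC)c(O)c1O | target

Total step count: 12 steps. Longest linear sequence: 11 steps (steps 1–6, then 8–12); step 7 is a one-step branch.

Steps most likely to fail

Step 8. The palladacycle may fail to open the oxetane, which is less electrophilic than an epoxide. Discrimination between the enantiotopic CH2 groups may be incomplete. β-Hydride loss from the palladium alkoxide may compete with C–O reductive elimination, and norbornene-incorporating side reactions of the ortho-unsubstituted aryl iodide are possible. The fallback uses known chemistry, sets out from bromide 7 and returns to the route at phenol 16. Commercial 7-hydroxychroman-4-one F1 is converted with MOMCl and i-Pr2NEt into 7-(methoxymethoxy)chroman-4-one F2. Palladium-catalysed ketone α-arylation of F2 with 7 (Pd2(dba)3, a bulky dialkylbiarylphosphine, NaOt-Bu, toluene, 80 °C) should give the racemic 3-[4-(benzyloxy)-2-methoxy-3-(methoxymethoxy)phenyl]-7-(methoxymethoxy)chroman-4-one F3. Asymmetric transfer hydrogenation with dynamic kinetic resolution (RuCl(p-cymene)[(R,R)-TsDPEN], HCO2H/Et3N), during which the enolisable C3 centre equilibrates, should give the cis-(3R,4R)-isoflavan-4-ol F4; the (R,R) ligand is expected by analogy with aryl ketone reductions, and the antipode is used if the sense proves opposite. Hydrogenolysis (H2, Pd/C, EtOH, trace AcOH) then removes the benzylic C4 hydroxyl and the benzyl ether in one operation and gives 16.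

Step 11. At the temperature of the rearrangement the new ortho-allyl phenol may react further: isomerisation of the side chain by the abnormal Claisen pathway, cyclisation of the phenol onto the alkene, or loss of the prenyl group. The fallback sets out from phenol 16 and returns at 20 without any thermal step. Amine-mediated ortho-bromination of the free phenol (NBS, cat. i-Pr2NH, CH2Cl2, −78 °C) should give the C5' bromophenol 6-bromo-4-[(3R)-7-(methoxymethoxy)chroman-3-yl]-3-methoxy-2-(methoxymethoxy)phenol F5. A γ-selective allyl–aryl Suzuki–Miyaura coupling with prenylboronic acid pinacol ester (Pd(OAc)2, a dialkylbiarylphosphine selected for branched selectivity, aq K3PO4, THF, 40 °C) should then attach the 1,1-dimethylallyl group directly to C5' and give 20.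

Step 6. Protodeboronation of the ortho-methoxy boronic acid under the alkoxide conditions and slow transmetalation at the hindered aryl may starve the coupling. The fallback sets out from bromide 7 and returns at oxetane 12. Palladium-catalysed arylation of diethyl malonate with 7 (Pd(OAc)2, P(t-Bu)3·HBF4, K3PO4, toluene, 80 °C) should give diethyl 2-[4-(benzyloxy)-2-methoxy-3-(methoxymethoxy)phenyl]malonate F6. LiAlH4 in THF reduces it to 2-[4-(benzyloxy)-2-methoxy-3-(methoxymethoxy)phenyl]propane-1,3-diol F7. One-pot monosulfonylation and Williamson closure (n-BuLi, TsCl, then n-BuLi, THF, 0 to 60 °C) proceeds through the monotosylate 2-[4-(benzyloxy)-2-methoxy-3-(methoxymethoxy)phenyl]-3-hydroxypropyl 4-methylbenzenesulfonate F8 to 12.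

Further compounds
F1 | step 8 | 7-hydroxychroman-4-one | O=C1CCOc2cc(O)ccc12
F2 | step 8 | 7-(methoxymethoxy)chroman-4-one | COCOc1ccc2C(=O)CCOc2c1
F3 | step 8 | racemic 3-[4-(benzyloxy)-2-methoxy-3-(methoxymethoxy)phenyl]-7-(methoxymethoxy)chroman-4-one | COc1c(C2COc3cc(OCOC)ccc3C2=O)ccc(OCc2ccccc2)c1OCOC
F4 | step 8 | (3R,4R)-3-[4-(benzyloxy)-2-methoxy-3-(methoxymethoxy)phenyl]-7-(methoxymethoxy)chroman-4-ol (cis) | COc1c([C@@H]2COc3cc(OCOC)ccc3[C@@H]2O)ccc(OCc2ccccc2)c1OCOC
F5 | step 11 | 6-bromo-4-[(3R)-7-(methoxymethoxy)chroman-3-yl]-3-methoxy-2-(methoxymethoxy)phenol | COc1c([C@@H]2COc3cc(OCOC)ccc3C2)cc(Br)c(O)c1OCOC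
F6 | step 6 | diethyl 2-[4-(benzyloxy)-2-methoxy-3-(methoxymethoxy)phenyl]malonate | CCOC(=O)C(C(=O)OCC)c1ccc(OCc2ccccc2)c(OCOC)c1OC
F7 | step 6 | 2-[4-(benzyloxy)-2-methoxy-3-(methoxymethoxy)phenyl]propane-1,3-diol | OCC(CO)c1ccc(OCc2ccccc2)c(OCOC)c1OC
F8 | step 6 | 2-[4-(benzyloxy)-2-methoxy-3-(methoxymethoxy)phenyl]-3-hydroxypropyl 4-methylbenzenesulfonate (racemic) | Cc1ccc(cc1)S(=O)(=O)OCC(CO)c1ccc(OCc2ccccc2)c(OCOC)c1OC
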